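## Structural features

The target is a 1,2-dioxane (O1–O2–C3–C4–C5–C6). C6 is a fully substituted peroxy carbon with a methyl group and a 4,8,12-trimethyltrideca-3,7,11-trienyl chain (three trisubstituted alkenes, two of them E); C3 is a secondary peroxy carbon with a 1-carboxyethyl group. There are three stereocentres: C6 (S) and C3 (S) face each other 1,4 across the ring with the two carbon chains cis, and the exocyclic Cα (S) is bonded directly to C3, its methyl group anti to O2 in the C4–C3–Cα–CO2H zigzag. Once present, the O–O bond rules out low-valent metals, hydride donors, phosphines and organometallic reagents; C3–H leaves the ring open to Kornblum–DeLaMare cleavage under base (only C6 is immune); the polyene is sensitive to strong acid and to unselective oxidants and reductants; the acid is β to a peroxy leaving group. The real difficulty is a configured quaternary peroxy carbon that must be related to C3 across the ring with almost no conformational bias (methyl and chain at C6 are nearly equal in size close to the ring) and to Cα beyond it, all without reductive or strongly basic steps. The feature used is that C3 has a single carbon substituent and lies between O2 and C4: it can be inserted as an aldehyde carbon between the oxygen of a C6 hydroperoxide and the alkene carbon that becomes C4, with a silyl group on that carbon directing and terminating the ring closure.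

## Logic of the disconnections

22 to 20. The two C–O bonds that raise C1 of the side chain to the carboxyl level are removed, leaving a primary alcohol. The acid is the most polar group and, as a β-peroxy carbonyl compound, the one most exposed to elimination, so it should appear last. The forward step must oxidise CH2OH to CO2H without base and without touching O–O or the three chain alkenes, passing quickly through 21.

20 to 19. The C4–H and C5–H bonds are cut, which puts a cis alkene back into the ring. That alkene is the footprint of the cyclisation terminator and cannot be avoided. The forward step needs a hydrogen-transfer reagent that leaves O–O intact, prefers one cis-disubstituted alkene over three trisubstituted ones, and is not basic, because C3–H in 19 is allylic as well as peroxy-substituted.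

19 to 17. The C1–O bond and the Cα–H bond are cut, turning the hydroxypropyl unit into an isopropenyl group. Cα sits next to C3, so its configuration can be read from the allylic C3–O bond, and the side chain shrinks to the carbons of a C4 enal. The borane must pick the 1,1-disubstituted alkene out of five C=C bonds and the face anti to C4, and the C–B oxidation must be run at neutral pH.

17 to 14 and 15. The O2–C3 and C3–C4 bonds are cut: C3 becomes the carbonyl carbon of 15, O2 the terminal oxygen of 14, and C4 the silicon-bearing carbon of a (Z)-vinylsilane. This is the only place where one carbon can be inserted between a peroxide oxygen and a carbon nucleophile already tied to C6. It gives the ring, two skeletal bonds, one stereocentre and all 24 carbons in one step, with C6 set beforehand. The forward step has to outrun acid-induced fragmentation of 14 and has to control C3 against a C6 centre that offers little bias. A check of the descriptors gives (3S,1Z) for 14, (3S,6S) for 17 and (2S,3S,6S) for 22, mutually consistent, so none of these structures needs correcting.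

14 to 13, 11 and 9. The O–H of the hydroperoxide is traded for an O–Si bond (13), the two alkene C–H bonds for an alkyne (11), and the C–Si bond is cut to a terminal alkyne and 10 (9). A free hydroperoxide cannot survive bases, boranes or carbanions, so it is carried as a silyl peroxide until the step before ring closure. The Z geometry, which the ring closure cannot do without, comes from a syn hydroboration with protonolysis.

9 to 7 and 8. The C≡C bond is cut to an aldehyde and a one-carbon diazo reagent. The aldehyde has a quaternary α-carbon, so it can neither epimerise nor lose the peroxide by Kornblum–DeLaMare cleavage. The forward step must be aprotic and cold to spare the silyl peroxide.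

7 to 6 and 4. The C1–C2 bond of a terminal glycol is restored. C1 of 1 is sacrificed on purpose: the oxygen that the epoxide leaves on C2 can only depart as a carbonyl oxygen, and any Peterson-type use of a C2 hydroxyl would expel silicon instead of keeping it. The diol is masked first so that the hydroperoxide is the only hydroxyl left to silylate, and the mask is chosen so that the glycol-cleaving reagent removes it.

4 to 2 and 3. The C3–OO bond is cut. Opening of a trisubstituted epoxide at its tertiary carbon with inversion is the one dependable stereospecific way to a configured tertiary hydroperoxide. The forward step must be regioselective for C3 and must not ionise fully.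

2 to 1. The two epoxide C–O bonds are cut. The allylic hydroxyl of 1 makes the epoxidation both site-selective among four alkenes and enantioselective, and all twenty carbons of 14 except the silicon-bearing one come from 1.

## Other disconnections considered

Alternative 1: Both C–O bonds of the peroxide (C3–O2 and C6–O1) are cut at once. Photosensitised oxygen would add across the diene of the acetonide of (1R,2S)-3-methylcyclohexa-3,5-diene-1,2-diol A1, anti to the dioxolane, to give the bicyclic endoperoxide A2. Acetonide hydrolysis and glycol cleavage would then excise the two-carbon bridge and leave cis-3-methyl-3,6-dihydro-1,2-dioxine-3,6-dicarbaldehyde A3.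
- In its favour: a concerted suprafacial [4+2] addition makes the ring, both C–O bonds and both ring stereocentres in one step; the bridge guarantees the cis relation of the two carbon arms; the reaction type is well established for this substrate class. On certainty of the ring-forming step this alternative is better than the chosen plan, whose step 9 has no direct precedent. On the ring alkene the two are equal: A3 and 17 need the same saturation.
- Against it here: descriptor bookkeeping shows that A2 of the required configuration comes from the (1R,2S)-diol, whereas the dioxygenase strains commonly used for arene cis-dihydroxylation are known to give the (1S,2R) antipode of a 3-methyl diol. The direct biocatalytic entry would therefore lead to the mirror-image ring unless the antipodal diol is secured by a detour.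
- A3 also carries two α-peroxy aldehydes that must be told apart, one on a carbon with a hydrogen (base cleavage, epimerisation). The whole C16 chain and the propionate unit including Cα would have to be built by olefinations after the peroxide exists, each leaving an alkene to reduce next to trisubstituted ones.
- Step economy: short up to A3 (about four steps), long afterwards. The chosen plan brings the chain intact from 1 and needs three steps after ring closure.

Alternative 2: No bond of the final ring is cut at the key stage; the quaternary peroxy carbon is fixed by desymmetrisation. 4-Hydroperoxy-4-methylcyclohexa-2,5-dien-1-one A4 would condense with a sacrificial aldehyde under a chiral phosphoric acid, and the peroxyhemiacetal hydroxyl would add to one enone arm to give the cis-fused trioxane A5.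
- In its favour: catalytic, no stoichiometric chiral reagent, a cheap achiral precursor, and a cascade of a kind already established for peroxyquinols. In precedent it is better than step 9, and in setting the tertiary C–OO centre it is at least the equal of steps 1 and 2.
- Against it here: A5 contains neither the O2–C3 bond nor a usable carbon framework. The trioxane must be dismantled, the carbocycle cleaved to free the two arms of C6, and the oxygen introduced at the β-carbon, which has no counterpart in the target, removed next to a peroxide. The 1,2-dioxane must still be closed in a second ring-forming step that sets C3 and Cα, and the chain and side chain built on.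
- Mechanistically both plans let a chiral Brønsted acid act on a peroxyhemiacetal, but in the chosen plan the aldehyde carbon stays as C3, while here it is thrown away. Step economy clearly favours the chosen plan.

Alternative 3: The cut is O1–C6. (4E)-1-Methoxy-4-methylhex-4-en-1-yl hydroperoxide A6 would be cyclised by a chiral bis(oxazoline) complex of divalent palladium with a quinone oxidant. The hydroperoxide oxygen attacks the methyl-bearing alkene carbon, and β-hydride elimination leaves a vinyl group on C6, giving 3-methoxy-6-methyl-6-vinyl-1,2-dioxane A7 as both acetal epimers.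
- In its favour: the ring is saturated from the start, so the chemoselective reduction of step 11 is not needed, and on this point the alternative is better. The C3 acetal is a handle through which a propionate enolate equivalent could bring in the whole side chain in one Lewis-acid-mediated substitution, which is equal to or shorter than steps 10 and 12. Oxidative cyclisation of unsaturated hydroperoxides with divalent palladium is a known reaction type.
- Against it here: high enantioselectivity in a Wacker-type closure that creates a fully substituted C–O centre would have to be developed, so the uncertainty only moves from C3 to C6. The vinyl group must be grown into the C16 trienyl chain after the peroxide is present, which means hydroboration and sp3–sp2 cross-coupling with zerovalent palladium or organometallic reagents next to O–O. The substitution at C3 would set C3 and Cα together with only the remote, weakly biasing C6 as control element.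
- In length the two routes would be comparable. The chosen plan has the chain arriving intact and two of three stereocentres (C6 by steps 1–2, Cα by step 10) resting on established control.

Key step: step 9

Remark: the sense of induction of the IDPi acid in step 9 cannot be derived from first principles; the step uses whichever antipode is matched with the (6S) centre.

Step 1
Reactants: 1 (2E,6E,10E)-geranylgeraniol
Product: 2 [(2R,3R)-3-methyl-3-[(3E,7E)-4,8,12-trimethyltrideca-3,7,11-trien-1-yl]oxiran-2-yl]methanol
Conditions: Ti(OiPr)4 (10 mol%), D-(−)-diisopropyl tartrate (12 mol%), t-BuOOH, 4 Å MS, CH2Cl2, −20 °C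
Reagents that add atoms: tert-butyl hydroperoxide, CC(C)(C)OO
Why: Sharpless asymmetric epoxidation: the allylic hydroxyl binds titanium, so only the 2,3-alkene of the tetraene is epoxidised; the D-(−)-tartrate delivers oxygen to the face that gives the (2R,3R)-epoxide, the mirror image of the L-tartrate outcome known for geraniol-type alcohols.

Step 2
Reactants: 2; 3 hydrogen peroxide
Product: 4 (2R,3S,6E,10E)-3-hydroperoxy-3,7,11,15-tetramethylhexadeca-6,10,14-triene-1,2-diol
Conditions: anhydrous H2O2 in Et2O (excess), H3PMo12O40 (2 mol%), 0 °C to rt
Reagents that add atoms: hydrogen peroxide, OO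
Why: Acid-catalysed perhydrolysis of a trisubstituted epoxide, a known reaction with molybdenum acid catalysts: H2O2 attacks the tertiary carbon in a borderline SN2 opening with inversion, which turns (3R) into the (3S) hydroperoxide and leaves C2 untouched; the nearest chain alkene cannot intercept the C3 cation through a favourable ring size.

Step 3
Reactants: 4
Product: 6 tert-butyl{[(2S,5E,9E)-2-[(4R)-2,2-dimethyl-1,3-dioxolan-4-yl]-6,10,14-trimethylpentadeca-5,9,13-trien-2-yl]peroxy}dimethylsilane, via acetonide hydroperoxide 5 (not isolated)
Conditions: Me2C(OMe)2, PPTS (cat.), acetone, rt; MeOH, then concentrate; TBSOTf, 2,6-lutidine, CH2Cl2, −78 °C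
Reagents that add atoms: 2,2-dimethoxypropane, COC(C)(C)OC; tert-butyldimethylsilyl trifluoromethanesulfonate, CC(C)(C)[Si](C)(C)OS(=O)(=O)C(F)(F)F
Why: Ketalisation under weak acid takes the terminal 1,2-diol as the five-membered dioxolane (faster than a six-membered trioxane through OOH), methanol returns any peroxyketal to OOH, and the hydroperoxide is then the only hydroxyl left for O-silylation; standard protecting-group chemistry that touches no stereocentre.

Step 4
Reactants: 6
Product: 7 (2S,5E,9E)-2-[(tert-butyldimethylsilyl)peroxy]-2,6,10,14-tetramethylpentadeca-5,9,13-trienal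
Conditions: H5IO6, EtOAc, 0 °C to rt
Reagents that add atoms: none
Why: Periodic acid hydrolyses a terminal acetonide and cleaves the freed glycol in one operation (Malaprade cleavage), a known one-pot reaction of terminal isopropylidene acetals in polyprenoids; the new aldehyde has a quaternary α-carbon, so it can neither epimerise nor undergo Kornblum–DeLaMare cleavage.

Step 5
Reactants: 7; 8 dimethyl (1-diazo-2-oxopropyl)phosphonate
Product: 9 tert-butyldimethyl{[(3S,6E,10E)-3,7,11,15-tetramethylhexadeca-6,10,14-trien-1-yn-3-yl]peroxy}silane
Conditions: NaOMe, THF, −78 to 0 °C
Reagents that add atoms: dimethyl (1-diazo-2-oxopropyl)phosphonate, CC(=O)C(=[N+]=[N-])P(=O)(OC)OC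
Why: Seyferth–Gilbert homologation in its Ohira–Bestmann form: methoxide unmasks the diazomethylphosphonate anion, Horner–Wadsworth–Emmons-type addition–elimination gives a diazoalkene, and the alkylidene carbene formed on loss of N2 rearranges by 1,2-hydride shift to the alkyne; the aprotic low-temperature variant is chosen so that the silyl peroxide is not solvolysed.

Step 6
Reactants: 9; 10 chlorotrimethylsilane
Product: 11 tert-butyldimethyl{[(3S,6E,10E)-3,7,11,15-tetramethyl-1-(trimethylsilyl)hexadeca-6,10,14-trien-1-yn-3-yl]peroxy}silane
Conditions: LiN(SiMe3)2, THF, −78 °C, 10 present from the start (in situ quench)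
Reagents that add atoms: chlorotrimethylsilane, C[Si](C)(C)Cl
Why: C-silylation of a lithium acetylide generated by a hindered amide base in the presence of the chlorosilane, so that no long-lived carbanion is exposed to the O–O bond.

Step 7
Reactants: 11
Product: 13 tert-butyldimethyl{[(1Z,3S,6E,10E)-3,7,11,15-tetramethyl-1-(trimethylsilyl)hexadeca-1,6,10,14-tetraen-3-yl]peroxy}silane, via alkenylborane 12 (not isolated)
Conditions: Cy2BH (preformed), THF, 0 °C; then AcOH, rt
Reagents that add atoms: none
Why: Hydroboration–protonolysis of a 1-silylalkyne: dicyclohexylborane adds syn with boron on the silicon-bearing carbon, away from the quaternary centre, and acetic acid replaces boron by hydrogen with retention, which places silicon cis to C3, i.e. the (Z)-vinylsilane; the trisubstituted chain alkenes are too hindered for Cy2BH at 0 °C.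

Step 8
Reactants: 13
Product: 14 (1Z,3S,6E,10E)-3-hydroperoxy-3,7,11,15-tetramethyl-1-(trimethylsilyl)hexadeca-1,6,10,14-tetraene
Conditions: HF·pyridine, pyridine, THF, 0 °C
Reagents that add atoms: none
Why: Fluoride cleaves the Si–O bond of the silyl peroxide under buffered, weakly acidic conditions; the vinyl C–Si bond and the tertiary allylic O–O unit are inert to HF·pyridine at 0 °C.

Step 9
Reactants: 14; 15 methacrolein
Product: 17 (3S,6S)-6-methyl-3-(prop-1-en-2-yl)-6-[(3E,7E)-4,8,12-trimethyltrideca-3,7,11-trien-1-yl]-3,6-dihydro-1,2-dioxine, via peroxyhemiacetal 16 (not isolated)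
Conditions: 15 (3 equiv), IDPi acid (5 mol%, antipode chosen for the (3S,6S) product; imidodiphosphorimidate from two 3,3′-bis[3,5-bis(trifluoromethyl)phenyl]-BINOL units, P=N–SO2CF3), CHCl3, −40 °C; pyridine quench
Reagents that add atoms: methacrolein, CC(=C)C=O
Why: Proposed new method: hydroperoxide 14 adds reversibly to the carbonyl group of 15 to give peroxyhemiacetal 16, which the confined acid ionises to an (E)-configured peroxycarbenium ion paired with the chiral IDPi anion; the closest known reaction types are the silyl-Prins cyclisation of (Z)-vinylsilyl homoallylic alcohols with aldehydes to cis-2,6-disubstituted dihydropyrans, Prins cyclisations under confined chiral Brønsted acids, and the capture of peroxycarbenium ions by allylsilanes. The silicon-bearing carbon (future C4) attacks the carbenium carbon (future C3) through a chair-like six-membered transition state in a 6-endo-trig closure in which both the C=C and the C=O+ units lie inside the forming ring, so that O2–C3 (condensation) and C3–C4 (cyclisation) are made in this order. The cation left at C5 is β to silicon and collapses by loss of the trimethylsilyl group, which the water of condensation takes up as Me3SiOH with return of the proton to the catalyst, leaving the cis ring alkene. C3 is the only new stereocentre: the (E)-cation puts the isopropenyl group pseudo-equatorial, and because methyl and the chain CH2 at C6 are nearly equal in size near the ring the two diastereomeric chairs are close in energy, so the 3S face has to be chosen by the catalyst pocket, which can tell a methyl group from a long chain that must leave the cavity. The step needs ipso regioselectivity (secured by silicon: attack through the other alkene carbon would give an α-silyl cation and a five-membered ring), the (Z) geometry (only it lets the silicon-bearing carbon reach the cation in a six-membered chair and deliver an endocyclic cis alkene), and preference for the vinylsilane over the nearest chain alkene (six-membered chair against a seven-membered ring). Hock cleavage of the tertiary allylic hydroperoxide is held back by excess 15, which keeps the OOH group bound as the hemiacetal whose C–OH ionises far more easily than the O–O bond, and by the low temperature; 15 has no α-hydrogen, so the cation cannot enolise. The product keeps a doubly allylic C3–O bond and an allylic C3–H, so the acid is quenched cold with pyridine and base is avoided afterwards.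

Step 10
Reactants: 17
Product: 19 (2R)-2-[(3S,6S)-6-methyl-6-[(3E,7E)-4,8,12-trimethyltrideca-3,7,11-trien-1-yl]-3,6-dihydro-1,2-dioxin-3-yl]propan-1-ol, via B-alkyl-9-BBN 18 (not isolated)
Conditions: 9-BBN, THF, 0 °C to rt; then H2O2 (3), pH 7 phosphate buffer, 0 °C
Reagents that add atoms: hydrogen peroxide, OO
Why: Hydroboration–oxidation with allylic-oxygen stereocontrol: 9-BBN reacts with the 1,1-disubstituted alkene far faster than with cis-disubstituted or trisubstituted ones; in the conformer with C3–H eclipsing the C=CH2 bond the borane approaches anti to C4, on the side of O2, as 2-methylalk-1-en-3-ol derivatives are known to do, which gives the O2/CH3-anti arrangement, (2R) in 19 and (2S) in the final acid. The C–B bond is oxidised at pH 7 because the allylic C3–H of the dihydrodioxine would undergo Kornblum–DeLaMare cleavage with base.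

Step 11
Reactants: 19
Product: 20 (2R)-2-[(3S,6S)-6-methyl-6-[(3E,7E)-4,8,12-trimethyltrideca-3,7,11-trien-1-yl]-1,2-dioxan-3-yl]propan-1-ol
Conditions: KO2C–N=N–CO2K, AcOH, MeOH/CH2Cl2, 0 °C to rt, added in portions
Reagents that add atoms: none
Why: Diimide reduction (concerted syn transfer of H2) does not cleave O–O and reacts faster with the cis-disubstituted ring alkene than with the trisubstituted chain alkenes; the acidic generation of diimide avoids base, and the reaction is stopped before the chain alkenes are touched.

Step 12
Reactants: 20
Product: 22 (2S)-2-[(3S,6S)-6-methyl-6-[(3E,7E)-4,8,12-trimethyltrideca-3,7,11-trien-1-yl]-1,2-dioxan-3-yl]propanoic acid, via aldehyde 21 (not isolated)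
Conditions: TEMPO (cat.), PhI(OAc)2, MeCN/H2O, 0 °C to rt
Reagents that add atoms: water, O
Why: Oxoammonium (TEMPO) oxidation with PhI(OAc)2 as terminal oxidant takes the primary alcohol through aldehyde 21 and its hydrate to the acid; the medium is weakly acidic, so neither β-elimination of the peroxide nor α-epimerisation is expected, and alkenes and O–O are inert to the reagent.

## Compound list

1 | (2E,6E,10E)-geranylgeraniol | CC(C)=CCC/C(C)=C/CC/C(C)=C/CC/C(C)=C/CO | starting material
2 | [(2R,3R)-3-methyl-3-[(3E,7E)-4,8,12-trimethyltrideca-3,7,11-trien-1-yl]oxiran-2-yl]methanol | CC(C)=CCC/C(C)=C/CC/C(C)=C/CC[C@@]1(C)O[C@@H]1CO | intermediate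
3 | hydrogen peroxide | OO | starting material
4 | (2R,3S,6E,10E)-3-hydroperoxy-3,7,11,15-tetramethylhexadeca-6,10,14-triene-1,2-diol | CC(C)=CCC/C(C)=C/CC/C(C)=C/CC[C@@](OO)(C)[C@H](O)CO | intermediate
5 | (2S,5E,9E)-2-[(4R)-2,2-dimethyl-1,3-dioxolan-4-yl]-6,10,14-trimethylpentadeca-5,9,13-trien-2-yl hydroperoxide | CC(C)=CCC/C(C)=C/CC/C(C)=C/CC[C@@](OO)(C)[C@H]1COC(C)(C)O1 | intermediate (not isolated)
6 | tert-butyl{[(2S,5E,9E)-2-[(4R)-2,2-dimethyl-1,3-dioxolan-4-yl]-6,10,14-trimethylpentadeca-5,9,13-trien-2-yl]peroxy}dimethylsilane | CC(C)=CCC/C(C)=C/CC/C(C)=C/CC[C@@](OO[Si](C)(C)C(C)(C)C)(C)[C@H]1COC(C)(C)O1 | intermediate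
7 | (2S,5E,9E)-2-[(tert-butyldimethylsilyl)peroxy]-2,6,10,14-tetramethylpentadeca-5,9,13-trienal | CC(C)=CCC/C(C)=C/CC/C(C)=C/CC[C@@](OO[Si](C)(C)C(C)(C)C)(C)C=O | intermediate
8 | dimethyl (1-diazo-2-oxopropyl)phosphonate | CC(=O)C(=[N+]=[N-])P(=O)(OC)OC | starting material
9 | tert-butyldimethyl{[(3S,6E,10E)-3,7,11,15-tetramethylhexadeca-6,10,14-trien-1-yn-3-yl]peroxy}silane | CC(C)=CCC/C(C)=C/CC/C(C)=C/CC[C@@](OO[Si](C)(C)C(C)(C)C)(C)C#C | intermediate
10 | chlorotrimethylsilane | C[Si](C)(C)Cl | starting material
11 | tert-butyldimethyl{[(3S,6E,10E)-3,7,11,15-tetramethyl-1-(trimethylsilyl)hexadeca-6,10,14-trien-1-yn-3-yl]peroxy}silane | CC(C)=CCC/C(C)=C/CC/C(C)=C/CC[C@@](OO[Si](C)(C)C(C)(C)C)(C)C#C[Si](C)(C)C | intermediate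
12 | [(1Z,3S,6E,10E)-3-[(tert-butyldimethylsilyl)peroxy]-3,7,11,15-tetramethyl-1-(trimethylsilyl)hexadeca-1,6,10,14-tetraen-1-yl]dicyclohexylborane | CC(C)=CCC/C(C)=C/CC/C(C)=C/CC[C@@](OO[Si](C)(C)C(C)(C)C)(C)/C=C(\[Si](C)(C)C)B(C1CCCCC1)C1CCCCC1 | intermediate (not isolated)
13 | tert-butyldimethyl{[(1Z,3S,6E,10E)-3,7,11,15-tetramethyl-1-(trimethylsilyl)hexadeca-1,6,10,14-tetraen-3-yl]peroxy}silane | CC(C)=CCC/C(C)=C/CC/C(C)=C/CC[C@@](OO[Si](C)(C)C(C)(C)C)(C)/C=C\[Si](C)(C)C | intermediate
14 | (1Z,3S,6E,10E)-3-hydroperoxy-3,7,11,15-tetramethyl-1-(trimethylsilyl)hexadeca-1,6,10,14-tetraene | CC(C)=CCC/C(C)=C/CC/C(C)=C/CC[C@@](OO)(C)/C=C\[Si](C)(C)C | intermediate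
15 | methacrolein | CC(=C)C=O | starting material
16 | 2-methyl-1-{[(1Z,3S,6E,10E)-3,7,11,15-tetramethyl-1-(trimethylsilyl)hexadeca-1,6,10,14-tetraen-3-yl]peroxy}prop-2-en-1-ol (both epimers at the hemiacetal carbon) | CC(C)=CCC/C(C)=C/CC/C(C)=C/CC[C@@](OOC(O)C(C)=C)(C)/C=C\[Si](C)(C)C | intermediate (not isolated)
17 | (3S,6S)-6-methyl-3-(prop-1-en-2-yl)-6-[(3E,7E)-4,8,12-trimethyltrideca-3,7,11-trien-1-yl]-3,6-dihydro-1,2-dioxine | CC(C)=CCC/C(C)=C/CC/C(C)=C/CC[C@@]1(C)C=C[C@@H](C(C)=C)OO1 | intermediate
18 | 9-{(2R)-2-[(3R,6S)-6-methyl-6-[(3E,7E)-4,8,12-trimethyltrideca-3,7,11-trien-1-yl]-3,6-dihydro-1,2-dioxin-3-yl]propyl}-9-borabicyclo[3.3.1]nonane | CC(C)=CCC/C(C)=C/CC/C(C)=C/CC[C@@]1(C)C=C[C@@H]([C@H](C)CB2C3CCCC2CCC3)OO1 | intermediate (not isolated)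
19 | (2R)-2-[(3S,6S)-6-methyl-6-[(3E,7E)-4,8,12-trimethyltrideca-3,7,11-trien-1-yl]-3,6-dihydro-1,2-dioxin-3-yl]propan-1-ol | CC(C)=CCC/C(C)=C/CC/C(C)=C/CC[C@@]1(C)C=C[C@@H]([C@H](C)CO)OO1 | intermediate
20 | (2R)-2-[(3S,6S)-6-methyl-6-[(3E,7E)-4,8,12-trimethyltrideca-3,7,11-trien-1-yl]-1,2-dioxan-3-yl]propan-1-ol | CC(C)=CCC/C(C)=C/CC/C(C)=C/CC[C@@]1(C)CC[C@@H]([C@H](C)CO)OO1 | intermediate
21 | (2S)-2-[(3S,6S)-6-methyl-6-[(3E,7E)-4,8,12-trimethyltrideca-3,7,11-trien-1-yl]-1,2-dioxan-3-yl]propanal | CC(C)=CCC/C(C)=C/CC/C(C)=C/CC[C@@]1(C)CC[C@@H]([C@H](C)C=O)OO1 | intermediate (not isolated)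
22 | (2S)-2-[(3S,6S)-6-methyl-6-[(3E,7E)-4,8,12-trimethyltrideca-3,7,11-trien-1-yl]-1,2-dioxan-3-yl]propanoic acid | CC(C)=CCC/C(C)=C/CC/C(C)=C/CC[C@@]1(C)CC[C@@H]([C@H](C)C(=O)O)OO1 | target

## Step count and least certain steps

Total: 12 steps from 1. Longest linear sequence: 12 steps (the route is fully linear; 3, 8, 10 and 15 are purchased).

Step 9 (key step, proposed new method). What may go wrong:
- acid-induced Hock fragmentation of the hydroperoxide outrunning ionisation of the hemiacetal;
- protodesilylation of the vinylsilane by the strong acid;
- capture of the cation by a chain alkene;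
- weak facial discrimination at C3, because C6 gives the chair almost no bias;
- loss of configuration at C3 through reversible ionisation of the doubly allylic C3–O bond.

Fallback with known chemistry (base-mediated conjugate addition of a hydroperoxide to an enoate), setting out from 7 and coming back at 22. Wittig reaction of 7 with Ph3P=CHCHO would give the (E)-enal F1. Diimide (as in step 11) would saturate only its electron-poor disubstituted C=C to give the saturated aldehyde F2. A second Wittig reaction with Ph3P=C(CH3)CO2CH3 would give the (E)-enoate F3, and HF·pyridine would free the hydroperoxide F4. Et2NH in CF3CH2OH would close the ring by 6-exo oxa-Michael addition. The (2S,3S,6S) methyl ester F5 would then have to be separated from its C3 and Cα epimers, since this closure controls neither centre. LiOH would give 22.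

Step 11. What may go wrong: over-reduction, because the rate gap between the hindered cis ring alkene (next to a quaternary carbon) and three trisubstituted chain alkenes may be too small for diimide. Fallback, setting out from 19 and coming back at 20: catalytic hydrogenation with H2 and RhCl(PPh3)3 in benzene. This replaces the hydrogen-transfer reagent by a metal catalyst whose rate falls steeply from cis-disubstituted to trisubstituted alkenes; insertion of monovalent rhodium into O–O would have to be watched. No new compound is formed.

Step 10. What may go wrong: poor facial selectivity at Cα, since the two allylic substituents of C3 that flank the alkene (O2 and the sp2 carbon C4) may be too weakly differentiated. Fallback, setting out from 14 and coming back at 19: Cα is taken from the chiral pool instead. Purchased methyl (R)-3-hydroxy-2-methylpropanoate would be silylated (TBSCl, imidazole) to the silyl ether ester F6 and reduced with i-Bu2AlH at −78 °C to (2R)-3-[(tert-butyldimethylsilyl)oxy]-2-methylpropanal F7. F7 would replace 15 in the annulation of step 9 to give the dihydrodioxine silyl ether F8, and HF·pyridine would give 19. This reuses the reaction of step 9, so it is available only once that step is in hand, and it carries the added risk of α-epimerisation of the aldehyde under acid.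

Step 7. What may go wrong: sluggish protonolysis of the hindered α-silyl alkenylborane, or attack of the borane or the acid on the silyl peroxide during a prolonged reaction. Fallback, setting out from 11 and coming back at 13: semihydrogenation with H2 (1 atm) over Pd/CaCO3 poisoned with Pb(OAc)2 and quinoline, a catalytic syn addition instead of hydroboration. Hydrogenolysis of O–O would have to be checked at low conversion. No new compound is formed.

Step 4. What may go wrong: loss of the silyl group from the peroxide under periodic acid, which would expose an α-hydroperoxy aldehyde to fragmentation. Fallback, setting out from 4 and coming back at 7: the diol is masked with a group that neutral periodate removes. PhB(OH)2 and MgSO4 in CH2Cl2 would give the phenylboronate hydroperoxide F9 (not isolated). TBSOTf and 2,6-lutidine would give the boronate silyl peroxide F10. NaIO4 in THF/pH 7 buffer would hydrolyse the boronate and cleave the glycol to 7. Oxidation of the C–B bond by the neighbouring hydroperoxide before silylation is the point to watch.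

## Further compounds

F1 | step 9 | (2E,4S,7E,11E)-4-[(tert-butyldimethylsilyl)peroxy]-4,8,12,16-tetramethylheptadeca-2,7,11,15-tetraenal | CC(C)=CCC/C(C)=C/CC/C(C)=C/CC[C@@](OO[Si](C)(C)C(C)(C)C)(C)/C=C/C=O
F2 | step 9 | (4S,7E,11E)-4-[(tert-butyldimethylsilyl)peroxy]-4,8,12,16-tetramethylheptadeca-7,11,15-trienal | CC(C)=CCC/C(C)=C/CC/C(C)=C/CC[C@@](OO[Si](C)(C)C(C)(C)C)(C)CCC=O
F3 | step 9 | methyl (2E,6S,9E,13E)-6-[(tert-butyldimethylsilyl)peroxy]-2,6,10,14,18-pentamethylnonadeca-2,9,13,17-tetraenoate | CC(C)=CCC/C(C)=C/CC/C(C)=C/CC[C@@](OO[Si](C)(C)C(C)(C)C)(C)CC/C=C(\C)C(=O)OC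
F4 | step 9 | methyl (2E,6S,9E,13E)-6-hydroperoxy-2,6,10,14,18-pentamethylnonadeca-2,9,13,17-tetraenoate | CC(C)=CCC/C(C)=C/CC/C(C)=C/CC[C@@](OO)(C)CC/C=C(\C)C(=O)OC
F5 | step 9 | methyl (2S)-2-[(3S,6S)-6-methyl-6-[(3E,7E)-4,8,12-trimethyltrideca-3,7,11-trien-1-yl]-1,2-dioxan-3-yl]propanoate | CC(C)=CCC/C(C)=C/CC/C(C)=C/CC[C@@]1(C)CC[C@@H]([C@H](C)C(=O)OC)OO1
F0 | step 11 | none | none
F6 | step 10 | methyl (2R)-3-[(tert-butyldimethylsilyl)oxy]-2-methylpropanoate | COC(=O)[C@H](C)CO[Si](C)(C)C(C)(C)C
F7 | step 10 | (2R)-3-[(tert-butyldimethylsilyl)oxy]-2-methylpropanal | O=C[C@H](C)CO[Si](C)(C)C(C)(C)C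
F8 | step 10 | tert-butyldimethyl{(2R)-2-[(3S,6S)-6-methyl-6-[(3E,7E)-4,8,12-trimethyltrideca-3,7,11-trien-1-yl]-3,6-dihydro-1,2-dioxin-3-yl]propoxy}silane | CC(C)=CCC/C(C)=C/CC/C(C)=C/CC[C@@]1(C)C=C[C@@H]([C@H](C)CO[Si](C)(C)C(C)(C)C)OO1
F0 | step 7 | none | none
F9 | step 4 | (2S,5E,9E)-6,10,14-trimethyl-2-[(4R)-2-phenyl-1,3,2-dioxaborolan-4-yl]pentadeca-5,9,13-trien-2-yl hydroperoxide | CC(C)=CCC/C(C)=C/CC/C(C)=C/CC[C@@](OO)(C)[C@H]1COB(c2ccccc2)O1
F10 | step 4 | tert-butyldimethyl{[(2S,5E,9E)-6,10,14-trimethyl-2-[(4R)-2-phenyl-1,3,2-dioxaborolan-4-yl]pentadeca-5,9,13-trien-2-yl]peroxy}silane | CC(C)=CCC/C(C)=C/CC/C(C)=C/CC[C@@](OO[Si](C)(C)C(C)(C)C)(C)[C@H]1COB(c2ccccc2)O1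
A1 | alternative 1 | acetonide of (1R,2S)-3-methylcyclohexa-3,5-diene-1,2-diol | CC1=CC=C[C@H]2OC(C)(C)O[C@@H]12
A2 | alternative 1 | 7,8-O-isopropylidene-1-methyl-2,3-dioxabicyclo[2.2.2]oct-5-ene-7,8-diol, peroxide bridge anti to the acetonide | C[C@@]12OO[C@@H](C=C1)[C@H]3OC(C)(C)O[C@@H]23
A3 | alternative 1 | (3R,6S)-3-methyl-3,6-dihydro-1,2-dioxine-3,6-dicarbaldehyde (cis) | C[C@@]1(C=O)OO[C@@H](C=C1)C=O
A4 | alternative 2 | 4-hydroperoxy-4-methylcyclohexa-2,5-dien-1-one | CC1(OO)C=CC(=O)C=C1
A5 | alternative 2 | cis-fused 3-isobutyl-8a-methyl-4a,5-dihydro-1,2,4-benzotrioxin-6(8aH)-one | O=C1C[C@@H]2O[C@H](CC(C)C)OO[C@]2(C)C=C1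
A6 | alternative 3 | (4E)-1-methoxy-4-methylhex-4-en-1-yl hydroperoxide | C/C=C(\C)CCC(OC)OO
A7 | alternative 3 | 3-methoxy-6-methyl-6-vinyl-1,2-dioxane, both acetal epimers | C=C[C@@]1(C)CCC(OC)OO1
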